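Readings and results were generated by integration on assumed constants; noise was put on by code.

**Late ceiling.** At late times the balance of the electrophile, the limiting reagent in beta and zeta, caps the answer: what has reacted stands as target or side product, and in the midnight and winter runs c(electrophile) + c(target) stays at the charge within scatter, so at most 100% can react. Both flasks are read earlier, though.

| setting | midnight | winter | zeta | beta |
|---|---|---|---|---|
| electrophile | 11 mM | 32 mM | 16 mM | 16 mM |
| nucleophile | 32 mM | 32 mM | 64.0 mM | 32.0 mM |
| remark | run made earlier | run made earlier |  |  |
| time |  |  | 10 min | 10 min |

| run | time / min | electrophile / % | target / % |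
|---|---|---|---|
| midnight | 0.500 | 95 | 6 |
| midnight | 1.50 | 87 | 16 |
| midnight | 3.00 | 76 | 22 |
| midnight | 4.00 | 70 | 29 |
| midnight | 6.00 | 62 | 39 |
| winter | 0.500 | 96 | 6 |
| winter | 1.50 | 89 | 11 |
| winter | 3.00 | 82 | 18 |
| winter | 4.00 | 77 | 23 |
| winter | 6.00 | 67 | 31 |

(readings scatter by 1.5 percentage points)

1. part of the electrophile that has reacted at the end, zeta
2. part of the electrophile that has reacted at the end, beta
3. what raising the concentration of nucleophile from its lowest to its highest value here does to the part of the electrophile that has reacted (changes below 5 percentage points count as none) (it falls / it rises / no change)

- the analysis behind the earlier runs scatters by 1.5 percentage points, standard deviation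
- steps under discussion: nucleophile + acid set free <-> protonated nucleophile; nucleophile <-> dormant form; acid set free + target -> side product; electrophile + nucleophile <-> acid set free + target

**Carried constant.** From a last reading I take the apparent pseudo-first-order constant k′, the logarithm of charge over remainder, divided by time. The midnight run gives 0.0797 /min and the winter run 0.0667 /min.

**My bracket.** Beta has the nucleophile charge of both runs, and its electrophile lies between theirs. So I expect midnight to give the upper edge, 54.9%, and winter the lower, 48.7%. Both edges are estimates: each stretches a constant read at 6.00 min to 10 min. For zeta I assume first order in nucleophile, which these runs cannot show, and scale k′ by the charges: 73.7% to 79.7%. Zeta's lower edge clears beta's upper edge by more than the margin, so I say it rises.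

**The forecast.** It gives 74% for zeta, on my lower edge, and 51% for beta, inside: “Raising the nucleophile should increase conversion.”

**The flask.** Zeta gives 75.3% and beta 48.0%, so it rises, by 27 percentage points; the difference in nucleophile charge is the main reason for that gap. Beta lies 0.70 points under my lower edge, less than the scatter of a reading.

    nucleophile + acid set free ⇌ protonated nucleophile, settled at all times (K = 37000 /M)
    nucleophile ⇌ dormant form (K = 0.180, k = 0.480 /min)
    acid set free + target → side product (k = 3.80 /M/min)
    electrophile + nucleophile ⇌ acid set free + target (K = 12.0, k = 3.40 /M/min)

**Shrinking supply.** A part of beta's shortfall is the shrinking supply of nucleophile: with that supply held, beta reaches 66.3%, while in fact 44% of the nucleophile charge stays free at 10.0 min. Beta's answer moves by 5 points at nucleophile charges of 27.8 mM or 36.6 mM. Beta's own k′ is 0.0655 /min; scaled to 54 mM of nucleophile it gives 66.9%, and that neighbouring flask reached 68.6%.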